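The plan cuts the two exocyclic C–C bonds at the vicinal trans CH–CH pair of the cyclopentane ring: C3–isopropenyl and C2–CH2 (the link to the six-membered ring). Read backwards, the methyl carbinol C1 is a former ketone carbon, so C2 and C3 map onto the α- and β-positions of cyclopent-2-enone. A single copper-catalysed asymmetric conjugate addition of isopropenylmagnesium bromide, with benzylation of the magnesium enolate in the same flask, unites the enone, the alkenyl unit and the complete arene fragment and sets both CH stereocentres. The electrophile is a hexasubstituted benzylic bromide already carrying the (S)-2-methylbutanoyl ketone and the ring methyl, its three phenols masked as allyl ethers removable without acid.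

Key step: step 7

Remark: the target is handled as the enol tautomer drawn in its SMILES, and the R descriptor of the quaternary ring carbon refers to that tautomer.
Remark: L is (R)-1-[(SP)-2-(diphenylphosphino)ferrocenyl]ethyldicyclohexylphosphine; it is assumed that this hand gives the 3R ketone with the alkenyl Grignard reagent, to be confirmed on a test scale, the mirror-image ligand being used otherwise.
Remark: allyl ethers are chosen over acetal protecting groups because, late in the route, a tertiary alcohol and an isopropenyl group lie within reach of an ortho phenol and acid would invite cyclisation to a chroman.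

Step 1
Reactants: 1 2-methylbenzene-1,3,5-triol (2-methylphloroglucinol); 2 (2S)-2-methylbutanoic acid
Product: 4 (2S)-2-methyl-1-(2,4,6-trihydroxy-3-methylphenyl)butan-1-one, via (2S)-2-methylbutanoyl chloride 3 (not isolated)
Conditions: 2, (COCl)2, cat. DMF, CH2Cl2, 0 °C to rt, evaporate; then 1, AlCl3, PhNO2/CH2Cl2, 0 °C to rt; cold aq. HCl
Reagents that add atoms: oxalyl chloride, ClC(=O)C(=O)Cl (gives only the chlorine of 3; no reagent atom remains in 4)
Why: Friedel–Crafts C-acylation of the electron-rich triol at one of its two equivalent free ring positions should stop at the mono-ketone because the first acyl group deactivates the ring, and the base-free medium at or below room temperature is chosen to keep the α-stereocentre of the acyl chloride intact.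

Step 2
Reactants: 4 (2S)-2-methyl-1-(2,4,6-trihydroxy-3-methylphenyl)butan-1-one
Product: 6 2,4,6-trihydroxy-3-methyl-5-[(2S)-2-methylbutanoyl]benzaldehyde, via aryl iminium chloride 5 (not isolated)
Conditions: POCl3, DMF, EtOAc, 0 °C to rt; then H2O, 50 °C
Reagents that add atoms: N,N-dimethylformamide, CN(C)C=O; water, O
Why: Vilsmeier–Haack formylation attacks the only remaining ring CH of the still electron-rich acylphloroglucinol, and hydrolysis of the iminium salt releases the aldehyde.

Step 3
Reactants: 6 2,4,6-trihydroxy-3-methyl-5-[(2S)-2-methylbutanoyl]benzaldehyde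
Product: 7 3-methyl-5-[(2S)-2-methylbutanoyl]-2,4,6-tris(prop-2-en-1-yloxy)benzaldehyde
Conditions: allyl bromide (excess), K2CO3, DMF, 50 °C
Reagents that add atoms: allyl bromide (3-bromoprop-1-ene), C=CCBr
Why: Williamson O-alkylation in a dipolar aprotic solvent with a potassium counter-ion should favour attack through oxygen over ring carbon on this fully substituted phenoxide bearing two carbonyl groups, and carbonate is too weak a base to exchange the hindered α-hydrogen of the ketone.

Step 4
Reactants: 7 3-methyl-5-[(2S)-2-methylbutanoyl]-2,4,6-tris(prop-2-en-1-yloxy)benzaldehyde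
Product: 8 (2S)-1-[3-(hydroxymethyl)-5-methyl-2,4,6-tris(prop-2-en-1-yloxy)phenyl]-2-methylbutan-1-one
Conditions: NaBH4, MeOH/THF, −10 °C
Reagents that add atoms: none
Why: Borohydride reduction should be chemoselective for the aldehyde because the α-branched aryl ketone, flanked by two ortho allyloxy groups, is twisted out of conjugation and shielded.

Step 5
Reactants: 8 (2S)-1-[3-(hydroxymethyl)-5-methyl-2,4,6-tris(prop-2-en-1-yloxy)phenyl]-2-methylbutan-1-one
Product: 9 (2S)-1-[3-(bromomethyl)-5-methyl-2,4,6-tris(prop-2-en-1-yloxy)phenyl]-2-methylbutan-1-one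
Conditions: CBr4, PPh3, CH2Cl2, 0 °C; short silica plug, used at once
Reagents that add atoms: tetrabromomethane, BrC(Br)(Br)Br
Why: The Appel reaction converts the benzylic alcohol under neutral conditions through an alkoxyphosphonium ion that bromide displaces, which suits a bromide that three oxygen donors make prone to ionisation.

Step 6
Reactants: 10 2-bromopropene
Product: 11 isopropenylmagnesium bromide (prop-1-en-2-ylmagnesium bromide)
Conditions: Mg turnings, cat. I2, 2-MeTHF, 40 °C; titrated
Reagents that add atoms: magnesium, [Mg]
Why: Grignard formation by insertion of magnesium into the vinylic C–Br bond is routine for 2-bromopropene, and 2-MeTHF keeps strongly coordinating THF out of the copper-catalysed step.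

Step 7
Reactants: 12 cyclopent-2-en-1-one; 11 isopropenylmagnesium bromide; 9 (2S)-1-[3-(bromomethyl)-5-methyl-2,4,6-tris(prop-2-en-1-yloxy)phenyl]-2-methylbutan-1-one
Product: 14 (2S,3R)-2-({3-methyl-5-[(2S)-2-methylbutanoyl]-2,4,6-tris(prop-2-en-1-yloxy)phenyl}methyl)-3-(prop-1-en-2-yl)cyclopentan-1-one, via bromomagnesium enolate 13 (not isolated)
Conditions: CuBr·SMe2 (5 mol %), L (6 mol %), t-BuOMe, −78 °C, slow addition of 11 to 12 (1.5 equiv each); then 9 (1 equiv), DMPU, −78 to −20 °C; aq. NH4Cl
Reagents that add atoms: none
Why: A chiral monovalent copper–diphosphine complex is transmetalated by 11 and transfers the isopropenyl group to the β-carbon of 12 through a π-complex and a trivalent copper σ-intermediate, whose reductive elimination leaves the regiodefined bromomagnesium enolate 13, which is then C-alkylated at the α-carbon by the benzylic bromide 9 in an SN2 reaction promoted by DMPU. The closest known reaction type is the copper-catalysed asymmetric conjugate addition of Grignard reagents to cyclic enones with alkylation of the magnesium enolate by a reactive halide (three-component coupling), and no ring is closed. C3 (R) is set by the ferrocenyl diphosphine on copper, and C2 (S) by the substrate, because the electrophile approaches the enolate face opposite the new C3 substituent, giving the trans ketone, which is also the more stable epimer. The step needs 1,4- over 1,2-addition, secured by the soft copper catalyst at −78 °C with slow addition of the Grignard reagent, and alkylation at C2 before the enolate can equilibrate, secured by the high reactivity of the electron-rich benzylic bromide and by keeping the enolate in excess over 9. The aryl ketone of 9 should be spared because two ortho allyloxy groups and the α-branch shield its carbonyl and its hindered α-hydrogen is less acidic than those of a cyclopentanone, so the (S)-2-methylbutanoyl centre should not exchange.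

Step 8
Reactants: 14 (2S,3R)-2-({3-methyl-5-[(2S)-2-methylbutanoyl]-2,4,6-tris(prop-2-en-1-yloxy)phenyl}methyl)-3-(prop-1-en-2-yl)cyclopentan-1-one
Product: 15 (2S)-1-[3-{[(1S,2R,5R)-2-hydroxy-2-methyl-5-(prop-1-en-2-yl)cyclopentyl]methyl}-5-methyl-2,4,6-tris(prop-2-en-1-yloxy)phenyl]-2-methylbutan-1-one
Conditions: MeMgBr, anhydrous CeCl3, THF, −78 °C; aq. NH4Cl
Reagents that add atoms: methylmagnesium bromide, C[Mg]Br
Why: Cerium-mediated 1,2-addition of the weakly basic methyl nucleophile should occur at the unhindered cyclopentanone and not at the shielded aryl ketone, and the methyl group should enter from the ring face opposite the adjacent C2 arylmethyl group, which sets the carbinol carbon as R with the hydroxyl cis to the CH2 link.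

Step 9
Reactants: 15 (2S)-1-[3-{[(1S,2R,5R)-2-hydroxy-2-methyl-5-(prop-1-en-2-yl)cyclopentyl]methyl}-5-methyl-2,4,6-tris(prop-2-en-1-yloxy)phenyl]-2-methylbutan-1-one
Product: 16 (2S)-1-[2,4,6-trihydroxy-3-{[(1S,2R,5R)-2-hydroxy-2-methyl-5-(prop-1-en-2-yl)cyclopentyl]methyl}-5-methylphenyl]-2-methylbutan-1-one
Conditions: Pd(PPh3)4 (5 mol %), morpholine (excess), THF, rt; NaH2PO4 buffer
Reagents that add atoms: none
Why: In this Tsuji–Trost deallylation zerovalent palladium ionises each aryl allyl ether to a π-allyl complex and a phenoxide, and excess morpholine captures the allyl unit, so the three phenols are freed under neutral conditions that leave the tertiary alcohol, the isopropenyl group and all stereocentres untouched.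

Step 10
Reactants: 16 (2S)-1-[2,4,6-trihydroxy-3-{[(1S,2R,5R)-2-hydroxy-2-methyl-5-(prop-1-en-2-yl)cyclopentyl]methyl}-5-methylphenyl]-2-methylbutan-1-one
Product: 17 (6R)-3,5-dihydroxy-4-{[(1S,2R,5R)-2-hydroxy-2-methyl-5-(prop-1-en-2-yl)cyclopentyl]methyl}-6-methyl-6-(3-methylbut-2-en-1-yl)-2-[(2S)-2-methylbutanoyl]cyclohexa-2,4-dien-1-one (target)
Conditions: prenyl bromide (1.1 equiv), NaOMe, MeOH, 0 °C; NaH2PO4 buffer; preparative HPLC to remove the epimer at the quaternary ring carbon
Reagents that add atoms: prenyl bromide (1-bromo-3-methylbut-2-ene), CC(C)=CCBr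
Why: Dearomatising C-alkylation of the acylphloroglucinol anion in a protic medium, which disfavours O-alkylation, should occur at the methyl-bearing ring carbon because the other alkyl-bearing carbon carries the bulky cyclopentylmethyl group and the acyl-bearing carbon is deactivated, while the remote stereocentres are expected to give little facial control, so the quaternary centre should form as both epimers and the 6R epimer 17 is obtained by chromatographic separation.

Compound list
1 | 2-methylbenzene-1,3,5-triol (2-methylphloroglucinol) | Cc1c(O)cc(O)cc1O | starting material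
2 | (2S)-2-methylbutanoic acid | CC[C@H](C)C(=O)O | starting material
3 | (2S)-2-methylbutanoyl chloride | CC[C@H](C)C(Cl)=O | intermediate
4 | (2S)-2-methyl-1-(2,4,6-trihydroxy-3-methylphenyl)butan-1-one | CC[C@H](C)C(=O)c1c(O)cc(O)c(C)c1O | intermediate
5 | N,N-dimethyl iminium chloride of aldehyde 6 (aryl–CH=NMe2+ Cl−) | C[N+](C)=Cc1c(O)c(C)c(O)c(C(=O)[C@@H](C)CC)c1O.[Cl-] | intermediate
6 | 2,4,6-trihydroxy-3-methyl-5-[(2S)-2-methylbutanoyl]benzaldehyde | O=Cc1c(O)c(C)c(O)c(C(=O)[C@@H](C)CC)c1O | intermediate
7 | 3-methyl-5-[(2S)-2-methylbutanoyl]-2,4,6-tris(prop-2-en-1-yloxy)benzaldehyde | O=Cc1c(OCC=C)c(C)c(OCC=C)c(C(=O)[C@@H](C)CC)c1OCC=C | intermediate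
8 | (2S)-1-[3-(hydroxymethyl)-5-methyl-2,4,6-tris(prop-2-en-1-yloxy)phenyl]-2-methylbutan-1-one | OCc1c(OCC=C)c(C)c(OCC=C)c(C(=O)[C@@H](C)CC)c1OCC=C | intermediate
9 | (2S)-1-[3-(bromomethyl)-5-methyl-2,4,6-tris(prop-2-en-1-yloxy)phenyl]-2-methylbutan-1-one | BrCc1c(OCC=C)c(C)c(OCC=C)c(C(=O)[C@@H](C)CC)c1OCC=C | intermediate
10 | 2-bromopropene | C=C(C)Br | starting material
11 | isopropenylmagnesium bromide | C=C(C)[Mg]Br | intermediate
12 | cyclopent-2-en-1-one | O=C1C=CCC1 | starting material
13 | bromomagnesium (3R)-3-(prop-1-en-2-yl)cyclopent-1-en-1-olate | C=C(C)[C@@H]1CCC(O[Mg]Br)=C1 | intermediate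
14 | (2S,3R)-2-({3-methyl-5-[(2S)-2-methylbutanoyl]-2,4,6-tris(prop-2-en-1-yloxy)phenyl}methyl)-3-(prop-1-en-2-yl)cyclopentan-1-one (2,3-trans) | C=C(C)[C@@H]1CCC(=O)[C@H]1Cc1c(OCC=C)c(C)c(OCC=C)c(C(=O)[C@@H](C)CC)c1OCC=C | intermediate
15 | (2S)-1-[3-{[(1S,2R,5R)-2-hydroxy-2-methyl-5-(prop-1-en-2-yl)cyclopentyl]methyl}-5-methyl-2,4,6-tris(prop-2-en-1-yloxy)phenyl]-2-methylbutan-1-one (hydroxyl cis to the CH2 link, isopropenyl trans to it) | C=C(C)[C@@H]1CC[C@@](C)(O)[C@H]1Cc1c(OCC=C)c(C)c(OCC=C)c(C(=O)[C@@H](C)CC)c1OCC=C | intermediate
16 | (2S)-1-[2,4,6-trihydroxy-3-{[(1S,2R,5R)-2-hydroxy-2-methyl-5-(prop-1-en-2-yl)cyclopentyl]methyl}-5-methylphenyl]-2-methylbutan-1-one | C=C(C)[C@@H]1CC[C@@](C)(O)[C@H]1Cc1c(O)c(C)c(O)c(C(=O)[C@@H](C)CC)c1O | intermediate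
17 | (6R)-3,5-dihydroxy-4-{[(1S,2R,5R)-2-hydroxy-2-methyl-5-(prop-1-en-2-yl)cyclopentyl]methyl}-6-methyl-6-(3-methylbut-2-en-1-yl)-2-[(2S)-2-methylbutanoyl]cyclohexa-2,4-dien-1-one | C=C(C)[C@@H]1CC[C@@](C)(O)[C@H]1CC1=C(O)[C@@](C)(CC=C(C)C)C(=O)C(C(=O)[C@@H](C)CC)=C1O | target

Total step count: 10. Longest linear sequence: 9 steps (steps 1–5, then 7–10); step 6 is a one-step side branch.

Steps most likely to fail

Step 7. The alkenyl Grignard reagent may be transferred with too little enantiofacial discrimination. C-benzylation of the magnesium enolate may also be slower than proton exchange with the product, which would scramble the enolate regiochemistry and cause double alkylation. The fallback sets out from 11 and 12 and comes back at 14. The same copper-catalysed addition is quenched with Me3SiCl/Et3N to give the silyl enol ether trimethyl{[(3R)-3-(prop-1-en-2-yl)cyclopent-1-en-1-yl]oxy}silane F1, which is isolated. This lets the conjugate addition be optimised and its enantiomeric purity checked without spending bromide 9. MeLi in THF at 0 °C then cleaves the O–Si bond to the regiodefined lithium enolate lithium (3R)-3-(prop-1-en-2-yl)cyclopent-1-en-1-olate F2. Its alkylation with 9 in THF/DMPU at −78 °C, from the face opposite the isopropenyl group, should give 14.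

Step 10. The alkylation proceeds without useful facial bias, so half of the material is lost to the epimer and the separation may be hard. Attack through oxygen, attack at the ring carbon bearing the cyclopentylmethyl group and a second alkylation of the acidic product may compete. The fallback sets out from 16 and comes back at 17 with no new isolated compound. It is a Tsuji–Trost prenylation with tert-butyl 3-methylbut-2-en-1-yl carbonate and Pd2(dba)3 with a phosphine in THF at rt. The soft π-prenyl palladium electrophile should react through carbon, at its less hindered allyl terminus and at the less hindered ring carbon, under neutral conditions. A C2-symmetric diphosphine (the diamide of trans-cyclohexane-1,2-diamine with 2-(diphenylphosphino)benzoic acid) in either hand can then be screened so that the catalyst decides the face.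

Step 5. The very electron-rich benzylic bromide may ionise during formation, filtration or storage and be lost to hydrolysis or self-alkylation. The fallback avoids any benzylic halide; it sets out from aldehyde 7 and enolate 13 (generated from 11 and 12 as in step 7) and comes back at 14. Aldol trapping of 13 with 7 at −78 °C gives the β-hydroxy ketone (2R,3R)-2-[hydroxy({3-methyl-5-[(2S)-2-methylbutanoyl]-2,4,6-tris(prop-2-en-1-yloxy)phenyl})methyl]-3-(prop-1-en-2-yl)cyclopentan-1-one F3 as both carbinol epimers. MsCl/Et3N in CH2Cl2 at 0 °C eliminates it (E1cB) to the benzylidene ketone (2E,3S)-2-({3-methyl-5-[(2S)-2-methylbutanoyl]-2,4,6-tris(prop-2-en-1-yloxy)phenyl}methylidene)-3-(prop-1-en-2-yl)cyclopentan-1-one F4, which keeps the spatial arrangement at C3; either alkene geometry serves. Conjugate reduction with [(Ph3P)CuH]6 in wet toluene, which leaves the isolated alkenes and the hindered aryl ketone alone, followed by protonation to the more stable trans ketone (brief Et3N equilibration if needed), gives 14.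

Further compounds
F1 | step 7 | trimethyl{[(3R)-3-(prop-1-en-2-yl)cyclopent-1-en-1-yl]oxy}silane | C=C(C)[C@@H]1CCC(O[Si](C)(C)C)=C1
F2 | step 7 | lithium (3R)-3-(prop-1-en-2-yl)cyclopent-1-en-1-olate | C=C(C)[C@@H]1CCC(O[Li])=C1
F0 | step 10 | none | none
F3 | step 5 | (2R,3R)-2-[hydroxy({3-methyl-5-[(2S)-2-methylbutanoyl]-2,4,6-tris(prop-2-en-1-yloxy)phenyl})methyl]-3-(prop-1-en-2-yl)cyclopentan-1-one, both carbinol epimers | C=C(C)[C@@H]1CCC(=O)[C@H]1C(O)c1c(OCC=C)c(C)c(OCC=C)c(C(=O)[C@@H](C)CC)c1OCC=C
F4 | step 5 | (2E,3S)-2-({3-methyl-5-[(2S)-2-methylbutanoyl]-2,4,6-tris(prop-2-en-1-yloxy)phenyl}methylidene)-3-(prop-1-en-2-yl)cyclopentan-1-one | C=C(C)[C@@H]1CCC(=O)/C1=C/c1c(OCC=C)c(C)c(OCC=C)c(C(=O)[C@@H](C)CC)c1OCC=C
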